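The dihydrobenzofuran is disconnected at O1–C7a and at the C7–OH bond: the two neighbouring oxygens on C7a (ring oxygen of the dihydrofuran ring) and C7 (phenol) of the benzo ring are read as the two ends of a C7–C7a aryne. In one flask, a fluoroarene is lithiated and loses LiF, the C2 alkoxide closes the five-membered ring at C7a, and the C7 anion left behind is borylated and oxidised to the phenol. The precursor is an open-chain, enantiopure 1-aryl-2-(5-bromo-2-fluorophenyl)propane-1,3-diol with a free benzylic hydroxyl and a trityl-capped primary hydroxyl; both stereocentres come from an Evans syn-aldol reaction, and the bromide later carries the acrylic acid through a Heck reaction.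

Key step: step 5

Remark: the heterocycle is numbered as a 1-benzofuran (O1, C2, C3, C3a, C4 to C7, C7a); the target is the trans (2R,3S) isomer.

Step 1
Reactants: 1 5-bromo-2-fluorophenylacetic acid; 2 (R)-4-benzyl-2-oxazolidinone
Product: 4 (R)-4-benzyl-3-[2-(5-bromo-2-fluorophenyl)acetyl]-1,3-oxazolidin-2-one, via mixed pivalic anhydride 3 (not isolated)
Conditions: PivCl, Et3N, THF, −20 °C; then 2, LiCl, −20 °C → rt
Reagents that add atoms: none
Why: N-acylation of an oxazolidinone through a mixed pivalic anhydride, in which the LiCl-activated oxazolidinone attacks the unhindered arylacetyl carbonyl and no strong base is present that could turn the arylacetic acid into a ketene.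

Step 2
Reactants: 4 (R)-4-benzyl-3-[2-(5-bromo-2-fluorophenyl)acetyl]-1,3-oxazolidin-2-one; 5 3,4-dimethoxybenzaldehyde
Product: 8 (R)-4-benzyl-3-[(2R,3R)-2-(5-bromo-2-fluorophenyl)-3-(3,4-dimethoxyphenyl)-3-hydroxypropanoyl]-1,3-oxazolidin-2-one, via Z-dibutylboron enolate 6 (not isolated), via dibutylboron aldolate 7 (not isolated)
Conditions: Bu2BOTf, i-Pr2NEt, CH2Cl2, −78 → 0 °C; 5, −78 → 0 °C; then pH 7 phosphate buffer, MeOH, 30% H2O2, 0 °C
Reagents that add atoms: none
Why: Evans syn-aldol reaction, in which the Z boron enolate reacts through a chair Zimmerman–Traxler transition state with the auxiliary carbonyl turned away from the enolate oxygen, so that the (R)-benzyl group screens one enolate face and both new stereocentres are set as (2R,3R), the syn arrangement that becomes C3 (S) and C2 (R) of the target.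

Step 3
Reactants: 8 (R)-4-benzyl-3-[(2R,3R)-2-(5-bromo-2-fluorophenyl)-3-(3,4-dimethoxyphenyl)-3-hydroxypropanoyl]-1,3-oxazolidin-2-one
Product: 9 (1R,2S)-2-(5-bromo-2-fluorophenyl)-1-(3,4-dimethoxyphenyl)propane-1,3-diol
Conditions: LiBH4, MeOH (1 equiv), THF, 0 °C
Reagents that add atoms: none
Why: Reductive cleavage of an N-acyl oxazolidinone by LiBH4, which attacks the side-chain carbonyl at 0 °C, frees the auxiliary for recovery and leaves both stereocentres and both aryl halides untouched (the descriptor of the aryl-bearing carbon changes from R to S only because the CIP ranking changes).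

Step 4
Reactants: 9 (1R,2S)-2-(5-bromo-2-fluorophenyl)-1-(3,4-dimethoxyphenyl)propane-1,3-diol
Product: 10 (1R,2S)-2-(5-bromo-2-fluorophenyl)-1-(3,4-dimethoxyphenyl)-3-(trityloxy)propan-1-ol
Conditions: TrCl, Et3N, DMAP (cat.), CH2Cl2, rt
Reagents that add atoms: trityl chloride, ClC(c1ccccc1)(c1ccccc1)c1ccccc1
Why: Selective tritylation (SN1-type etherification), in which the very bulky trityl electrophile reacts with the primary hydroxyl and not with the hindered secondary benzylic one.

Step 5
Reactants: 10 (1R,2S)-2-(5-bromo-2-fluorophenyl)-1-(3,4-dimethoxyphenyl)-3-(trityloxy)propan-1-ol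
Product: 15 (2R,3S)-5-bromo-2-(3,4-dimethoxyphenyl)-3-[(trityloxy)methyl]-2,3-dihydro-1-benzofuran-7-ol, via dilithiated fluoroarene alkoxide 11 (not isolated), via aryne lithium alkoxide 12 (not isolated), via C7-lithio dihydrobenzofuran 13 (not isolated), via lithium aryl triisopropoxyborate 14 (not isolated)
Conditions: lithium 2,2,6,6-tetramethylpiperidide (LiTMP, 3.5 equiv, made from the amine and n-BuLi), THF, −78 °C, then −30 °C; B(OiPr)3, −78 → 0 °C; 30% H2O2, aq NaOH, 0 °C → rt
Reagents that add atoms: hydrogen peroxide, OO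
Why: Two equivalents of the hindered amide remove the hydroxyl proton and then the future C7 proton, the only ring hydrogen next to fluorine and the most acidic one (ortho to F, meta to Br), and on warming the ortho-fluoroaryllithium sheds LiF to give the only possible aryne, C7–C7a, because the other neighbour of the C–F carbon is C3a, which carries the side chain and no hydrogen. The tethered lithium alkoxide then adds in the ring plane to C7a (5-exo-dig with respect to the aryne bond, forming O1–C7a and the dihydrofuran ring), which places the carbanion on C7 beside the new ring oxygen, where induction, O–Li coordination and the surplus of base should keep it metalated against the liberated amine. The closest known reaction type is the intramolecular addition of a tethered alkoxide to an aryne generated from an ortho-fluoroaryllithium with capture of the resulting aryllithium by an electrophile; here the electrophile is B(OiPr)3, and alkaline H2O2 oxidises the aryl borate by 1,2-shift of the aryl group from boron to oxygen, so the hydroxyl ends exactly on C7. No stereocentre is formed or touched, since the new bonds are made at arene carbons only: the (R) carbinol carbon becomes C2, the (S) benzylic carbon becomes C3, and the syn open chain appears as the trans ring. The selectivities needed are lithiation beside F and not beside Br (secured by the stronger acidifying effect of F and by an amide base that does not exchange with C–Br), addition at C7a only (secured by the tether, since attack at C7 cannot close a ring), and cyclisation of the secondary oxygen only (secured by the trityl cap on the primary oxygen, which would otherwise close an equally five-membered ring and which, unlike a silyl group, cannot migrate to the alkoxide).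

Step 6
Reactants: 15 (2R,3S)-5-bromo-2-(3,4-dimethoxyphenyl)-3-[(trityloxy)methyl]-2,3-dihydro-1-benzofuran-7-ol; 16 methyl acrylate
Product: 17 methyl (E)-3-[(2R,3S)-2-(3,4-dimethoxyphenyl)-7-hydroxy-3-[(trityloxy)methyl]-2,3-dihydro-1-benzofuran-5-yl]prop-2-enoate
Conditions: Pd(OAc)2 (cat.), P(o-tol)3, Et3N, DMF, 100 °C
Reagents that add atoms: none
Why: Mizoroki–Heck reaction, in which zerovalent palladium inserts into the C5–Br bond, adds syn across the acrylate and leaves by syn β-hydride elimination to give the E alkene, under amine-base conditions that bromophenols and trityl ethers tolerate.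

Step 7
Reactants: 17 methyl (E)-3-[(2R,3S)-2-(3,4-dimethoxyphenyl)-7-hydroxy-3-[(trityloxy)methyl]-2,3-dihydro-1-benzofuran-5-yl]prop-2-enoate
Product: 19 (E)-3-[(2R,3S)-2-(3,4-dimethoxyphenyl)-7-hydroxy-3-(hydroxymethyl)-2,3-dihydro-1-benzofuran-5-yl]prop-2-enoic acid, via methyl ester diol 18 (not isolated)
Conditions: TsOH·H2O (cat.), MeOH/THF, rt; then aq LiOH, rt; then 1 M HCl to pH 3, 0 °C
Reagents that add atoms: lithium hydroxide, [Li+].[OH-]
Why: Acid-catalysed methanolysis of the trityl ether (SN1, the trityl cation is taken up by methanol) followed in the same flask by ester saponification, with catalytic acid at room temperature too mild to ionise the C2–O1 benzylic ether and with the trityl methyl ether washed out of the basic aqueous phase before the acid is set free.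

Compound list
1 | 5-bromo-2-fluorophenylacetic acid | OC(=O)Cc1cc(Br)ccc1F | starting material
2 | (R)-4-benzyl-2-oxazolidinone | O=C1OC[C@@H](Cc2ccccc2)N1 | starting material
3 | 2-(5-bromo-2-fluorophenyl)acetic pivalic anhydride | CC(C)(C)C(=O)OC(=O)Cc1cc(Br)ccc1F | intermediate
4 | (R)-4-benzyl-3-[2-(5-bromo-2-fluorophenyl)acetyl]-1,3-oxazolidin-2-one | O=C1OC[C@@H](Cc2ccccc2)N1C(=O)Cc1cc(Br)ccc1F | intermediate
5 | 3,4-dimethoxybenzaldehyde | COc1ccc(C=O)cc1OC | starting material
6 | (R)-4-benzyl-3-[(Z)-2-(5-bromo-2-fluorophenyl)-1-(dibutylboryloxy)ethenyl]-1,3-oxazolidin-2-one | O=C1OC[C@@H](Cc2ccccc2)N1/C(OB(CCCC)CCCC)=C/c1cc(Br)ccc1F | intermediate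
7 | (R)-4-benzyl-3-[(2R,3R)-2-(5-bromo-2-fluorophenyl)-3-(dibutylboryloxy)-3-(3,4-dimethoxyphenyl)propanoyl]-1,3-oxazolidin-2-one | O=C1OC[C@@H](Cc2ccccc2)N1C(=O)[C@H](c1cc(Br)ccc1F)[C@@H](OB(CCCC)CCCC)c1ccc(OC)c(OC)c1 | intermediate
8 | (R)-4-benzyl-3-[(2R,3R)-2-(5-bromo-2-fluorophenyl)-3-(3,4-dimethoxyphenyl)-3-hydroxypropanoyl]-1,3-oxazolidin-2-one | O=C1OC[C@@H](Cc2ccccc2)N1C(=O)[C@H](c1cc(Br)ccc1F)[C@@H](O)c1ccc(OC)c(OC)c1 | intermediate
9 | (1R,2S)-2-(5-bromo-2-fluorophenyl)-1-(3,4-dimethoxyphenyl)propane-1,3-diol | COc1ccc([C@H](O)[C@H](CO)c2cc(Br)ccc2F)cc1OC | intermediate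
10 | (1R,2S)-2-(5-bromo-2-fluorophenyl)-1-(3,4-dimethoxyphenyl)-3-(trityloxy)propan-1-ol | COc1ccc([C@H](O)[C@H](COC(c2ccccc2)(c2ccccc2)c2ccccc2)c2cc(Br)ccc2F)cc1OC | intermediate
11 | lithium (1R,2S)-2-(5-bromo-2-fluoro-3-lithiophenyl)-1-(3,4-dimethoxyphenyl)-3-(trityloxy)propan-1-olate | COc1ccc([C@H](O[Li])[C@H](COC(c2ccccc2)(c2ccccc2)c2ccccc2)c2cc(Br)cc([Li])c2F)cc1OC | intermediate
12 | lithium (1R,2S)-2-(5-bromo-2,3-didehydrophenyl)-1-(3,4-dimethoxyphenyl)-3-(trityloxy)propan-1-olate (the C7–C7a aryne) | COc1ccc([C@H](O[Li])[C@H](COC(c2ccccc2)(c2ccccc2)c2ccccc2)C2=CC(Br)=CC#C2)cc1OC | intermediate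
13 | [(2R,3S)-5-bromo-2-(3,4-dimethoxyphenyl)-3-[(trityloxy)methyl]-2,3-dihydro-1-benzofuran-7-yl]lithium | COc1ccc([C@@H]2Oc3c([Li])cc(Br)cc3[C@H]2COC(c4ccccc4)(c4ccccc4)c4ccccc4)cc1OC | intermediate
14 | lithium [(2R,3S)-5-bromo-2-(3,4-dimethoxyphenyl)-3-[(trityloxy)methyl]-2,3-dihydro-1-benzofuran-7-yl]tri(propan-2-yloxy)borate | COc1ccc([C@@H]2Oc3c([B-](OC(C)C)(OC(C)C)OC(C)C)cc(Br)cc3[C@H]2COC(c4ccccc4)(c4ccccc4)c4ccccc4)cc1OC.[Li+] | intermediate
15 | (2R,3S)-5-bromo-2-(3,4-dimethoxyphenyl)-3-[(trityloxy)methyl]-2,3-dihydro-1-benzofuran-7-ol | COc1ccc([C@@H]2Oc3c(O)cc(Br)cc3[C@H]2COC(c4ccccc4)(c4ccccc4)c4ccccc4)cc1OC | intermediate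
16 | methyl acrylate | C=CC(=O)OC | starting material
17 | methyl (E)-3-[(2R,3S)-2-(3,4-dimethoxyphenyl)-7-hydroxy-3-[(trityloxy)methyl]-2,3-dihydro-1-benzofuran-5-yl]prop-2-enoate | COc1ccc([C@@H]2Oc3c(O)cc(/C=C/C(=O)OC)cc3[C@H]2COC(c4ccccc4)(c4ccccc4)c4ccccc4)cc1OC | intermediate
18 | methyl (E)-3-[(2R,3S)-2-(3,4-dimethoxyphenyl)-7-hydroxy-3-(hydroxymethyl)-2,3-dihydro-1-benzofuran-5-yl]prop-2-enoate | COc1ccc([C@@H]2Oc3c(O)cc(/C=C/C(=O)OC)cc3[C@H]2CO)cc1OC | intermediate
19 | (E)-3-[(2R,3S)-2-(3,4-dimethoxyphenyl)-7-hydroxy-3-(hydroxymethyl)-2,3-dihydro-1-benzofuran-5-yl]prop-2-enoic acid | COc1ccc([C@@H]2Oc3c(O)cc(/C=C/C(=O)O)cc3[C@H]2CO)cc1OC | target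

Total step count: 7
Longest linear sequence: 7 steps (from 1 to 19)

Steps most likely to fail

Step 5. Before the borate arrives, the C7 aryllithium may be protonated by the 2,2,6,6-tetramethylpiperidine set free in the two deprotonations. Lithium and bromine may also change places between molecules while the mixture is warmed for LiF loss, so that boron ends on the wrong carbon or on none. The fallback removes both the amine and the bromide; it sets out from 2 and 5 and comes back to the route at 17.
- Commercially available 5-chloro-2-fluorophenylacetic acid F1 would be taken through the chemistry of steps 1 to 4.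
- Acylation of 2 would give (R)-4-benzyl-3-[2-(5-chloro-2-fluorophenyl)acetyl]-1,3-oxazolidin-2-one F2.
- The Evans syn-aldol reaction with 5 would give (R)-4-benzyl-3-[(2R,3R)-2-(5-chloro-2-fluorophenyl)-3-(3,4-dimethoxyphenyl)-3-hydroxypropanoyl]-1,3-oxazolidin-2-one F3.
- LiBH4 cleavage would give (1R,2S)-2-(5-chloro-2-fluorophenyl)-1-(3,4-dimethoxyphenyl)propane-1,3-diol F4.
- Tritylation would give (1R,2S)-2-(5-chloro-2-fluorophenyl)-1-(3,4-dimethoxyphenyl)-3-(trityloxy)propan-1-ol F5.
- An aryl chloride does not exchange with alkyllithiums at −78 °C. F5 would therefore be deprotonated at oxygen with n-BuLi and lithiated beside fluorine with s-BuLi in THF, then warmed, borylated and oxidised as in step 5. With no proton donor in the flask this should give (2R,3S)-5-chloro-2-(3,4-dimethoxyphenyl)-3-[(trityloxy)methyl]-2,3-dihydro-1-benzofuran-7-ol F6.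
- A Heck reaction of the aryl chloride with 16 (Pd2(dba)3, P(t-Bu)3, Cy2NMe, dioxane, 110 °C) would then deliver 17.

Step 3. While the hindered imide is being reduced, the alkoxide may fragment by retro-aldol reaction, the acidic α-aryl centre may epimerise, or hydride may open the ring carbonyl of the auxiliary. The fallback separates cleavage from reduction; it sets out from 8 and comes back at 9.
- LiOH/H2O2 in THF/H2O at 0 °C, which attacks the side-chain carbonyl selectively and quickly, would give (2R,3R)-2-(5-bromo-2-fluorophenyl)-3-(3,4-dimethoxyphenyl)-3-hydroxypropanoic acid F7 and recovered 2.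
- BH3·THF would then reduce the carboxylic acid to the primary alcohol 9 under non-basic conditions that leave the aryl halides alone.

Step 6. Insertion of palladium into the electron-rich C5–Br bond, para to the ring oxygen and beside a phenoxide, may be slow at 100 °C. The catalyst could then decompose and the bromide be lost by reduction, or the phenol could add to the acrylate. The fallback replaces the Heck reaction by a Suzuki–Miyaura coupling; it sets out from 15 and comes back at 17.
- 15 would be coupled with commercially available methyl (E)-3-(4,4,5,5-tetramethyl-1,3,2-dioxaborolan-2-yl)prop-2-enoate (PdCl2(dppf), K3PO4, dioxane/H2O, 70 °C).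
- The alkene geometry is carried in the boronate, and no excess acrylate is present.

Further compounds
F1 | step 5 | 5-chloro-2-fluorophenylacetic acid | OC(=O)Cc1cc(Cl)ccc1F
F2 | step 5 | (R)-4-benzyl-3-[2-(5-chloro-2-fluorophenyl)acetyl]-1,3-oxazolidin-2-one | O=C1OC[C@@H](Cc2ccccc2)N1C(=O)Cc1cc(Cl)ccc1F
F3 | step 5 | (R)-4-benzyl-3-[(2R,3R)-2-(5-chloro-2-fluorophenyl)-3-(3,4-dimethoxyphenyl)-3-hydroxypropanoyl]-1,3-oxazolidin-2-one | O=C1OC[C@@H](Cc2ccccc2)N1C(=O)[C@H](c1cc(Cl)ccc1F)[C@@H](O)c1ccc(OC)c(OC)c1
F4 | step 5 | (1R,2S)-2-(5-chloro-2-fluorophenyl)-1-(3,4-dimethoxyphenyl)propane-1,3-diol | COc1ccc([C@H](O)[C@H](CO)c2cc(Cl)ccc2F)cc1OC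
F5 | step 5 | (1R,2S)-2-(5-chloro-2-fluorophenyl)-1-(3,4-dimethoxyphenyl)-3-(trityloxy)propan-1-ol | COc1ccc([C@H](O)[C@H](COC(c2ccccc2)(c2ccccc2)c2ccccc2)c2cc(Cl)ccc2F)cc1OC
F6 | step 5 | (2R,3S)-5-chloro-2-(3,4-dimethoxyphenyl)-3-[(trityloxy)methyl]-2,3-dihydro-1-benzofuran-7-ol | COc1ccc([C@@H]2Oc3c(O)cc(Cl)cc3[C@H]2COC(c4ccccc4)(c4ccccc4)c4ccccc4)cc1OC
F7 | step 3 | (2R,3R)-2-(5-bromo-2-fluorophenyl)-3-(3,4-dimethoxyphenyl)-3-hydroxypropanoic acid | OC(=O)[C@H](c1cc(Br)ccc1F)[C@@H](O)c1ccc(OC)c(OC)c1
F0 | step 6 | none | none
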